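Count how long the X of a dosed flask has really stood in it, not how long the clock has run.

| flask | X | L | temperature | remark | time |
|---|---|---|---|---|---|
| north | 0.10 M (in portions, 4) | 0.041 M | 10 °C | run made earlier; portions every 30 s |  |
| west | 0.10 M (in portions, 4) | 0.11 M | 25 °C | run made earlier; portions every 30 s |  |
| south | 0.10 M (in portions, 4) | 0.23 M | 10 °C | run made earlier; portions every 30 s |  |
| larch | 0.10 M (in portions, 4) | 0.200 M | 25 °C | the portions of X follow each other after 30 s, the first at the start | 3.0 min |
| birch | 0.10 M | 0.0500 M | 25 °C | everything together at the start | 3.0 min |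

| run | time / min | J / % | X / % |
|---|---|---|---|
| north | 0.500 | 0 | 26.1 |
| north | 1.00 | 0 | 49.2 |
| north | 3.00 | 1.4 | 101.2 |
| north | 6.00 | 0 | 99.8 |
| west | 0.250 | 0 | 24.2 |
| west | 0.500 | 0.5 | 24.9 |
| west | 1.33 | 0.4 | 74.7 |
| west | 3.00 | 5.8 | 95.1 |
| south | 0.500 | 1.3 | 25.5 |
| south | 1.00 | 0 | 49.9 |
| south | 3.00 | 3.6 | 100.4 |
| south | 6.00 | 21.5 | 79.4 |

(readings scatter by 1 percentage point)

* which one finishes higher in amount of J, in percent of the X charged ("neither" within 2 percentage points) (larch / birch / neither)
* amount of J at the end, in percent of the X charged, larch
* amount of J at the end, in percent of the X charged, birch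

- steps thought possible: X + L + J -> 2 J; X + L -> J

1. Two extremes bracket larch. With the whole charge at the start, X stands for 3.0 min; with the whole charge arriving at the last portion, for 1.50 min. The staircase lies between them: the mean portion comes 0.750 min late, so the exposure, meaning minutes at full charge of X while none is consumed, is 2.25 min, less than 3.0 min and more than 1.50 min.

2. South climbs from 3.6% J at 3.00 min to 21.5% at 6.00 min, which reads as autocatalysis on a weak direct step. J plus a small seed, the J-equivalent supplied by the direct step, then multiplies by e raised to a growth number, taken as proportional to L times exposure at one temperature and one charge of X. The ratio of J to the rest of the charge rises in south at 0.664 /min, which puts the seed near 1.04% of the charge. That rough reading of the seed is taken over unchanged from 10 °C to 25 °C, as an assumption.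

3. West, on the same staircase, reads 5.8% at 3.00 min, which reads as a growth number of 1.88. Scaling by L and exposure gives 1.14 for birch, hence 2.22% J. By this estimate birch spends hardly any of its X.

4. Larch scales to 3.42, and the mean alone gives 30.9%. That figure counts X as untouched, although 30.9% J is taken from X. So split larch: up to the last portion the exposure equals 0.750 min, giving 2.22% J. The ratio of J plus seed to X then grows over 1.50 min to 0.326, which means 23.8% J.

The forecast, “Larch finishes higher, despite dosing.”, gives 21% for larch, lower than the 23.8% reckoned here, and 2.3% for birch.

The flasks give 26.5% J in larch and 2.01% in birch, so larch finishes higher.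

    X + L + J → 2 J (k = 1.50 /M²/s, Ea = 41.0 kJ/mol)
    X + L → J (k = 0.00110 /M/s, Ea = 79.0 kJ/mol)
    (constants at 25 °C)

At 3.00 min in larch, the step with J uses X 36 times as fast as the direct step, with X at 73.5% and J at 26.5%. With these constants the exposure 2.25 min gives larch a growth number of 4.05, while birch, exposed for 3.0 min, has 1.35 and stands at 98.0% X and 2.01% J.

The data are calculated from invented constants; the scatter is artificial.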